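The route rests on disconnecting the two C–isopropyl bonds at the benzylic methine carbons that join C3 and C5 of the acylphloroglucinol ring to C6 of each 2,2,4,4-tetramethylcyclohexane-1,3,5-trione ring. Without its isopropyl group, each methine is the β-carbon of an exocyclic C=C activated by two ring carbonyls. One copper-catalysed, ligand-controlled double conjugate addition of an isopropyl–metal reagent to the tri-O-benzyl bis(arylidene trione) should therefore form both C–C bonds and both R stereocentres in a single operation, with no ring closure. The precursor arises from isobutyrylphloroglucinol by diformylation, tribenzylation and double Knoevenagel condensation with syncarpic acid; hydrogenolysis completes the synthesis.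

Key step: step 5

Remark on configuration: with the priorities trione ring carbon > aryl carbon > isopropyl > H, both stereocentres of the target are R, so the target is the C2-symmetric (R,R) isomer and not the meso form.

Remark on the isopropyl donor: diisopropylzinc is used, because an alkylmagnesium halide is expected to add to so electrophilic an alkylidene 1,3-dicarbonyl without copper and so bypass the chiral catalyst.

Remark on the ligand: the phosphoramidite antipode that delivers isopropyl to the Re face of each benzylic carbon is the one used; the sense is to be checked on a small scale.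

Step 1
Reactants: 1 phloroglucinol; 2 isobutyryl chloride
Product: 3 isobutyrylphloroglucinol [2-methyl-1-(2,4,6-trihydroxyphenyl)propan-1-one]
Conditions: AlCl3 (4 equiv), PhNO2, 0 °C → 60 °C; then ice/aq. HCl
Reagents that add atoms: none
Why: Friedel–Crafts acylation of the electron-rich triphenol, in which the first acyl group (a chelated vinylogous acid) deactivates the ring enough that monoacylation should predominate.

Step 2
Reactants: 3 isobutyrylphloroglucinol
Product: 5 2,4,6-trihydroxy-5-(2-methylpropanoyl)benzene-1,3-dicarbaldehyde, via bis-iminium dichloride 4 (not isolated)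
Conditions: POCl3 (4 equiv), DMF, EtOAc, 0 °C → 40 °C; then H2O, 60 °C
Reagents that add atoms: N,N-dimethylformamide CN(C)C=O; water O
Why: Twofold Vilsmeier–Haack formylation at the only two free ring positions, each ortho or para to all three hydroxyl groups and meta to the acyl group, followed by hydrolysis of the iminium groups on aqueous work-up.

Step 3
Reactants: 5 2,4,6-trihydroxy-5-(2-methylpropanoyl)benzene-1,3-dicarbaldehyde
Product: 6 2,4,6-tris(benzyloxy)-5-(2-methylpropanoyl)benzene-1,3-dicarbaldehyde
Conditions: BnBr (4.5 equiv), K2CO3 (6 equiv), Bu4NI (cat.), DMF, 60 °C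
Reagents that add atoms: benzyl bromide BrCc1ccccc1
Why: Williamson etherification of the three acidic phenols in a polar aprotic medium, where attack through oxygen is favoured and C-benzylation would have to break aromaticity at a fully substituted ring carbon.

Step 4
Reactants: 6 2,4,6-tris(benzyloxy)-5-(2-methylpropanoyl)benzene-1,3-dicarbaldehyde; 7 syncarpic acid (2,2,4,4-tetramethylcyclohexane-1,3,5-trione)
Product: 8 tri-O-benzyl bis(arylidene trione), 6,6'-{[2,4,6-tris(benzyloxy)-5-(2-methylpropanoyl)-1,3-phenylene]dimethanylylidene}bis(2,2,4,4-tetramethylcyclohexane-1,3,5-trione)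
Conditions: 7 (2.2 equiv), piperidine (0.2 equiv), AcOH (0.2 equiv), toluene, reflux, azeotropic removal of water
Reagents that add atoms: none
Why: Double Knoevenagel condensation of the acidic cyclic 1,3-dione with both aldehydes, driven by water removal; the flanking benzyloxy groups should hinder addition of a second trione, and the symmetric trione gives no alkene isomers.

Step 5
Reactants: 8 tri-O-benzyl bis(arylidene trione); 9 diisopropylzinc
Product: 11 tri-O-benzyl (R,R)-myrtucommulone A, via bis(isopropylzinc) enolate 10 (not isolated)
Conditions: i-Pr2Zn (3.5 equiv, 1 M in toluene), Cu(OTf)2 (10 mol %), BINOL N,N-bis(1-phenylethyl)phosphoramidite (20 mol %; the diastereomer with both 1-phenylethyl centres opposite in descriptor to the BINOL axis, as the single enantiomer that gives (R,R)-11), degassed toluene, Ar, −40 → −20 °C; then 1 M HCl, 0 °C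
Reagents that add atoms: none
Why: Proposed new method: the dialkylzinc reduces Cu(II) to a Cu(I)–phosphoramidite complex, which takes an isopropyl group from zinc, binds the electron-poor exocyclic C=C as a π-complex, adds oxidatively to give a benzylic Cu(III) species and reductively eliminates to form the C–isopropyl bond, leaving an isopropylzinc trione enolate that is protonated on work-up. The closest known reaction type is the copper/phosphoramidite-catalysed conjugate addition of dialkylzincs to arylidene Meldrum's acids and alkylidene malonates, extended here to an arylidene cyclohexanetrione and run at two sites of one molecule. No ring is closed. Each stereocentre is set under catalyst control by the chiral ligand on copper, which must deliver isopropyl to the Re face of each benzylic carbon (priorities trione carbon > aryl carbon > H) to give R; the ortho benzyloxy groups twist the arene out of the alkene plane and so differentiate the faces, and because the two sites react independently a wrong-face event gives mainly the meso diastereomer, which is to be removed by chromatography. The step needs 1,4-addition only and no attack at the aryl ketone or the ring carbonyls: a dialkylzinc does not add without copper and does not attack ketones, the acceptor cannot enolise because C2 and C4 of the trione ring are quaternary, and the benzyl ethers prevent phenoxide formation and oxa-cyclisation onto the enone.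

Step 6
Reactants: 11 tri-O-benzyl (R,R)-myrtucommulone A
Product: 12 (R,R)-myrtucommulone A
Conditions: H2 (1 atm), 10% Pd/C, EtOAc, rt
Reagents that add atoms: none
Why: Hydrogenolysis of the three benzyl aryl ethers under neutral conditions should leave the hindered ketones, the tetrasubstituted enols and the two benzylic C–H stereocentres untouched, and avoids the acid that would promote cyclodehydration or retro-Michael scrambling.

Compound list
1 | phloroglucinol | Oc1cc(O)cc(O)c1 | starting material
2 | isobutyryl chloride | CC(C)C(Cl)=O | starting material
3 | isobutyrylphloroglucinol, 2-methyl-1-(2,4,6-trihydroxyphenyl)propan-1-one | CC(C)C(=O)c1c(O)cc(O)cc1O | intermediate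
4 | [2,4,6-trihydroxy-5-(2-methylpropanoyl)-1,3-phenylene]bis(N,N-dimethylmethaniminium) dichloride | CC(C)C(=O)c1c(O)c(C=[N+](C)C)c(O)c(C=[N+](C)C)c1O.[Cl-].[Cl-] | intermediate
5 | 2,4,6-trihydroxy-5-(2-methylpropanoyl)benzene-1,3-dicarbaldehyde (2,4-diformyl-6-isobutyrylphloroglucinol) | CC(C)C(=O)c1c(O)c(C=O)c(O)c(C=O)c1O | intermediate
6 | 2,4,6-tris(benzyloxy)-5-(2-methylpropanoyl)benzene-1,3-dicarbaldehyde | CC(C)C(=O)c1c(OCc2ccccc2)c(C=O)c(OCc2ccccc2)c(C=O)c1OCc1ccccc1 | intermediate
7 | syncarpic acid, 2,2,4,4-tetramethylcyclohexane-1,3,5-trione | CC1(C)C(=O)CC(=O)C(C)(C)C1=O | starting material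
8 | tri-O-benzyl 2,4-bis[(3,3,5,5-tetramethyl-2,4,6-trioxocyclohexylidene)methyl]-6-isobutyrylphloroglucinol | CC(C)C(=O)c1c(OCc2ccccc2)c(C=C2C(=O)C(C)(C)C(=O)C(C)(C)C2=O)c(OCc2ccccc2)c(C=C2C(=O)C(C)(C)C(=O)C(C)(C)C2=O)c1OCc1ccccc1 | intermediate
9 | diisopropylzinc | CC(C)[Zn]C(C)C | starting material
10 | bis(isopropylzinc) enolate of 11, both benzylic centres R | CC(C)C(=O)c1c(OCc2ccccc2)c([C@H](C2=C(O[Zn]C(C)C)C(C)(C)C(=O)C(C)(C)C2=O)C(C)C)c(OCc2ccccc2)c([C@H](C2=C(O[Zn]C(C)C)C(C)(C)C(=O)C(C)(C)C2=O)C(C)C)c1OCc1ccccc1 | intermediate
11 | tri-O-benzyl (R,R)-myrtucommulone A | CC(C)C(=O)c1c(OCc2ccccc2)c([C@H](C2=C(O)C(C)(C)C(=O)C(C)(C)C2=O)C(C)C)c(OCc2ccccc2)c([C@H](C2=C(O)C(C)(C)C(=O)C(C)(C)C2=O)C(C)C)c1OCc1ccccc1 | intermediate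
12 | (R,R)-myrtucommulone A | CC(C)C(=O)c1c(O)c([C@H](C2=C(O)C(C)(C)C(=O)C(C)(C)C2=O)C(C)C)c(O)c([C@H](C2=C(O)C(C)(C)C(=O)C(C)(C)C2=O)C(C)C)c1O | target

Total step count: 6. Longest linear sequence: 6 steps (1 → 3 → 5 → 6 → 8 → 11 → 12).

Steps most likely to fail

Step 5 (the step proposed as a new method). The risks are poor facial selectivity at the twisted, doubly ortho-substituted arylidene, and ligand-free or oxygen-initiated radical isopropyl transfer. β-Hydride transfer from the isopropyl–metal species (conjugate reduction) and a stalled second addition are further risks. The fallback uses known chemistry, sets out from 3 and 7 and rejoins the route at 12. Compound 7 is condensed with isobutyraldehyde (piperidine, then dilute acid) to give isobutylidene syncarpic acid F1. Compound 3 is then alkylated at both free ring carbons by Friedel–Crafts-type Michael addition to F1 (2 equiv, NaH, THF, rt). This should give myrtucommulone A as the mixture of (R,R), (S,S) and meso isomers F2. Preparative HPLC on a chiral stationary phase would then furnish the (R,R) isomer 12.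

Step 4. Condensation may stall at the second hindered formyl group, a further trione may add to the newly formed acceptor, or the alkene may be cleaved hydrolytically on work-up. The fallback sets out from 6 and 7 and rejoins at 8. Stirring 6 and 7 with piperidine (2.2 equiv) in EtOH/CH2Cl2 at rt should give the bis-Mannich base F3. In F3 each benzylic carbon carries a piperidine, so no Michael acceptor is exposed while free trione is present. After isolation, cold 1 M HCl in a two-phase CH2Cl2 system would expel piperidine and release 8.

Step 3. Alkylation of the doubly hydrogen-bonded hydroxyl groups may be incomplete, or alkylation may occur through carbon with loss of aromaticity. The fallback sets out from 5 and rejoins at 6. A Mitsunobu etherification with benzyl alcohol (PPh3, DIAD, THF, 0 °C → rt) uses the acidic phenols as pronucleophiles without generating a free ambident phenoxide. This should give 6 directly, with no compound outside the list (F0).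

Further compounds
F1 | step 5 | isobutylidene syncarpic acid, 2,2,4,4-tetramethyl-6-(2-methylpropylidene)cyclohexane-1,3,5-trione | CC(C)C=C1C(=O)C(C)(C)C(=O)C(C)(C)C1=O
F2 | step 5 | myrtucommulone A as the mixture of (R,R), (S,S) and meso isomers | CC(C)C(=O)c1c(O)c(C(C2=C(O)C(C)(C)C(=O)C(C)(C)C2=O)C(C)C)c(O)c(C(C2=C(O)C(C)(C)C(=O)C(C)(C)C2=O)C(C)C)c1O
F3 | step 4 | bis-Mannich base of 6 with syncarpic acid and piperidine, mixture of stereoisomers | CC(C)C(=O)c1c(OCc2ccccc2)c(C(N2CCCCC2)C2=C(O)C(C)(C)C(=O)C(C)(C)C2=O)c(OCc2ccccc2)c(C(N2CCCCC2)C2=C(O)C(C)(C)C(=O)C(C)(C)C2=O)c1OCc1ccccc1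
F0 | step 3 | none | none
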